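**Retrosynthetic overview**
- The quinone and the primary alcohol are unmasked together in the last step: (NH4)2Ce(NO3)6 acts on a hydroquinone dimethyl ether whose CH2OH is carried as a PMB ether.
- C12′–C13′ and the only stereocentre come from an (R)-TRIP-catalysed γ-allylboration of a (2E)-2-(PMBOCH2)-enal with a tertiary α,α-dimethylallyl boronate, which transfers a linear prenyl group (the new step).
- The enal comes from the C10′ aldehyde by a one-pot oxa-Michael/Horner–Wadsworth–Emmons reaction with trimethyl 2-phosphonoacrylate and PMB alkoxide, then ester → CHO; the E geometry places CH2O cis to the chain.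
- The C10′ aldehyde comes from terminal bromohydrin/oxirane/periodate cleavage of an aryl farnesyl arene, itself made by copper-catalysed aryl–allyl coupling.
- No ring is built: the six-membered ring is bought as the arene and oxidised to the quinone last; the oxirane of step 2 is transient and is cleaved in step 3.

Assumption: 1-bromo-2,5-dimethoxy-3-methylbenzene, (2E,6E)-farnesyl bromide, trimethyl 2-phosphonoacrylate and prenol are taken as catalogue chemicals; chain positions are numbered C1′–C15′ from the ring, and the target carbinol C12′ is R as read from the SMILES.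

**Step 1**
Reactants: 1 1-bromo-2,5-dimethoxy-3-methylbenzene; 2 (2E,6E)-farnesyl bromide
Product: 4 1,4-dimethoxy-2-methyl-6-[(2E,6E)-3,7,11-trimethyldodeca-2,6,10-trien-1-yl]benzene, via aryllithium 3 (not isolated)
Conditions: n-BuLi, THF, −78 °C; CuBr·SMe2 (10 mol%); then 2, −78 → 0 °C
Reagents that add atoms: none
Why: Br–Li exchange gives aryllithium 3, which under monovalent-copper catalysis displaces the primary allylic bromide in SN2 fashion (copper-catalysed aryl–allyl coupling) with both E olefins retained.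

**Step 2**
Reactants: 4 1,4-dimethoxy-2-methyl-6-[(2E,6E)-3,7,11-trimethyldodeca-2,6,10-trien-1-yl]benzene
Product: 6 3-[(3E,7E)-9-(2,5-dimethoxy-3-methylphenyl)-3,7-dimethylnona-3,7-dien-1-yl]-2,2-dimethyloxirane (racemic), via bromohydrin 5 (not isolated)
Conditions: NBS, THF/H2O (3:1), 0 °C; then K2CO3, MeOH, rt
Reagents that add atoms: water O (oxirane oxygen); N-bromosuccinimide O=C1CCC(=O)N1Br (its Br is present in 5 only)
Why: van Tamelen terminal bromohydrin formation (the coiled polyene exposes the terminal trisubstituted olefin to Br+, water opens the bromonium ion at the tertiary carbon) followed by base-induced oxirane closure; the new centre is racemic and is erased in step 3.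

**Step 3**
Reactants: 6 3-[(3E,7E)-9-(2,5-dimethoxy-3-methylphenyl)-3,7-dimethylnona-3,7-dien-1-yl]-2,2-dimethyloxirane
Product: 7 (4E,8E)-10-(2,5-dimethoxy-3-methylphenyl)-4,8-dimethyldeca-4,8-dienal
Conditions: H5IO6, THF/H2O, 0 °C
Reagents that add atoms: none
Why: Periodic acid hydrolyses the oxirane and cleaves the resulting glycol in one pot (Malaprade glycol cleavage), giving the C10′ aldehyde and acetone without touching the trisubstituted olefins or the arene.

**Step 4**
Reactants: 7 (4E,8E)-10-(2,5-dimethoxy-3-methylphenyl)-4,8-dimethyldeca-4,8-dienal; 8 trimethyl 2-phosphonoacrylate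
Product: 10 methyl (2E,6E,10E)-12-(2,5-dimethoxy-3-methylphenyl)-2-{[(4-methoxybenzyl)oxy]methyl}-6,10-dimethyldodeca-2,6,10-trienoate, via phosphonate carbanion 9 (not isolated)
Conditions: 4-MeOC6H4CH2OH, NaH, THF, 0 °C; 8, −20 → 0 °C; then 7, 0 °C → rt
Reagents that add atoms: 4-methoxybenzyl alcohol COc1ccc(CO)cc1
Why: Tandem oxa-Michael/Horner–Wadsworth–Emmons olefination: the alkoxide adds to the phosphonoacrylate to give stabilised carbanion 9, which olefinates the aldehyde with the usual E preference of α-branched phosphonoacetates (ester trans to the chain, CH2OPMB cis to C9′); the minor Z isomer is removed by chromatography.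

**Step 5**
Reactants: 10 methyl (2E,6E,10E)-12-(2,5-dimethoxy-3-methylphenyl)-2-{[(4-methoxybenzyl)oxy]methyl}-6,10-dimethyldodeca-2,6,10-trienoate
Product: 11 (2Z,6E,10E)-12-(2,5-dimethoxy-3-methylphenyl)-2-{[(4-methoxybenzyl)oxy]methyl}-6,10-dimethyldodeca-2,6,10-trien-1-ol
Conditions: i-Bu2AlH (2.5 equiv), CH2Cl2, −78 °C; aq. KNaC4H4O6 work-up
Reagents that add atoms: none
Why: 1,2-Reduction of the enoate by i-Bu2AlH at low temperature gives the allylic alcohol and leaves the PMB ether, the arene and the olefin geometry intact (the descriptor changes to Z only through CIP priorities).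

**Step 6**
Reactants: 11 (2Z,6E,10E)-12-(2,5-dimethoxy-3-methylphenyl)-2-{[(4-methoxybenzyl)oxy]methyl}-6,10-dimethyldodeca-2,6,10-trien-1-ol
Product: 12 (2E,6E,10E)-12-(2,5-dimethoxy-3-methylphenyl)-2-{[(4-methoxybenzyl)oxy]methyl}-6,10-dimethyldodeca-2,6,10-trienal
Conditions: MnO2, CH2Cl2, rt
Reagents that add atoms: none
Why: Neutral MnO2 allylic oxidation gives the enal (CHO trans to the chain, the thermodynamically preferred geometry) without E/Z isomerisation or base-induced loss of the PMBO group.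

**Step 7**
Reactants: 13 prenol (3-methylbut-2-en-1-ol)
Product: 14 methyl 3-methylbut-2-en-1-yl carbonate
Conditions: ClCO2Me, pyridine, CH2Cl2, 0 °C → rt
Reagents that add atoms: methyl chloroformate COC(=O)Cl
Why: O-Acylation of the primary allylic alcohol with the chloroformate (pyridine scavenges HCl) gives the allylic carbonate needed for SN2′ borylation.

**Step 8**
Reactants: 14 methyl 3-methylbut-2-en-1-yl carbonate
Product: 15 4,4,5,5-tetramethyl-2-(2-methylbut-3-en-2-yl)-1,3,2-dioxaborolane (α,α-dimethylallyl-Bpin)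
Conditions: B2pin2, CuCl (5 mol%), 1,3-dimesitylimidazolium chloride (5 mol%), NaOt-Bu (15 mol%), THF, rt
Reagents that add atoms: bis(pinacolato)diboron CC1(C)OB(OC1(C)C)B1OC(C)(C)C(C)(C)O1
Why: Copper-catalysed γ-selective boryl substitution of an allylic carbonate: LCu–Bpin adds across the olefin with boron on the γ-carbon and β-elimination releases CO2 and methoxide, so the tertiary allylboronate forms and, as a pinacol ester, does not undergo 1,3-boron shift.

**Step 9**
Reactants: 12 (2E,6E,10E)-12-(2,5-dimethoxy-3-methylphenyl)-2-{[(4-methoxybenzyl)oxy]methyl}-6,10-dimethyldodeca-2,6,10-trienal; 15 4,4,5,5-tetramethyl-2-(2-methylbut-3-en-2-yl)-1,3,2-dioxaborolane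
Product: 17 (5R,6E,10E,14E)-16-(2,5-dimethoxy-3-methylphenyl)-6-{[(4-methoxybenzyl)oxy]methyl}-2,10,14-trimethylhexadeca-2,6,10,14-tetraen-5-ol, via borate ester 16 (not isolated)
Conditions: (R)-TRIP (10 mol%), 15 (1.5 equiv), 4 Å MS, toluene, −30 → 0 °C; then aq. NaHCO3
Reagents that add atoms: none
Why: Proposed new method: chiral-phosphoric-acid-catalysed γ-allylboration of an α-branched 2-(alkoxymethyl)enal with a tertiary α,α-dimethylallyl pinacolboronate — the P–OH hydrogen-bonds to a boronate oxygen and P=O to the formyl H in a closed Zimmerman–Traxler chair with the alkenyl group equatorial, C–C bond formation at the unsubstituted γ-CH2 delivers the linear prenyl group, the uncatalysed background is slow for the hindered tertiary boronate, and the (R)-catalyst pocket is expected to expose the Re face of the aldehyde (the sense seen with aryl and cinnamyl aldehydes) to set (R)-C12′, to be confirmed by Mosher analysis; the closest known reaction type is TRIP-catalysed allyl- and crotylboration of aldehydes with pinacol allylboronates, including the kinetic resolution of secondary α-substituted allylboronates.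

**Step 10**
Reactants: 17 (5R,6E,10E,14E)-16-(2,5-dimethoxy-3-methylphenyl)-6-{[(4-methoxybenzyl)oxy]methyl}-2,10,14-trimethylhexadeca-2,6,10,14-tetraen-5-ol
Product: 19 2-[(2E,6E,10E,12R)-12-hydroxy-11-(hydroxymethyl)-3,7,15-trimethylhexadeca-2,6,10,14-tetraen-1-yl]-6-methylcyclohexa-2,5-diene-1,4-dione (CNP0201434.1), via quinone PMB ether 18 (not isolated)
Conditions: (NH4)2Ce(NO3)6 (5 equiv), MeCN/H2O (4:1), 0 °C, 30 min
Reagents that add atoms: water O (both quinone oxygens)
Why: Oxidative demethylation of the 1,4-dimethoxyarene by tetravalent cerium gives the para-quinone within minutes (carbonyl oxygens from water) and the remaining oxidant cleaves the PMB ether to the primary alcohol and anisaldehyde; no base or reductant follows, so C12′ and the olefin geometries are untouched.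

**Compound list**
1 | 1-bromo-2,5-dimethoxy-3-methylbenzene | COc1cc(C)c(OC)c(Br)c1 | starting material
2 | (2E,6E)-1-bromo-3,7,11-trimethyldodeca-2,6,10-triene (farnesyl bromide) | CC(C)=CCC/C(C)=C/CC/C(C)=C/CBr | starting material
3 | (2,5-dimethoxy-3-methylphenyl)lithium | [Li]c1cc(OC)cc(C)c1OC | intermediate (not isolated)
4 | 1,4-dimethoxy-2-methyl-6-[(2E,6E)-3,7,11-trimethyldodeca-2,6,10-trien-1-yl]benzene | COc1cc(C)c(OC)c(C/C=C(C)/CC/C=C(C)/CCC=C(C)C)c1 | intermediate
5 | (6E,10E)-3-bromo-12-(2,5-dimethoxy-3-methylphenyl)-2,6,10-trimethyldodeca-6,10-dien-2-ol (racemic) | COc1cc(C)c(OC)c(C/C=C(C)/CC/C=C(C)/CCC(Br)C(C)(C)O)c1 | intermediate (not isolated)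
6 | 3-[(3E,7E)-9-(2,5-dimethoxy-3-methylphenyl)-3,7-dimethylnona-3,7-dien-1-yl]-2,2-dimethyloxirane (racemic) | COc1cc(C)c(OC)c(C/C=C(C)/CC/C=C(C)/CCC2OC2(C)C)c1 | intermediate
7 | (4E,8E)-10-(2,5-dimethoxy-3-methylphenyl)-4,8-dimethyldeca-4,8-dienal | COc1cc(C)c(OC)c(C/C=C(C)/CC/C=C(C)/CCC=O)c1 | intermediate
8 | methyl 2-(dimethoxyphosphoryl)prop-2-enoate (trimethyl 2-phosphonoacrylate) | COC(=O)C(=C)P(=O)(OC)OC | starting material
9 | sodium salt of the carbanion of methyl 2-(dimethoxyphosphoryl)-3-[(4-methoxybenzyl)oxy]propanoate | COC(=O)[C-](COCc1ccc(OC)cc1)P(=O)(OC)OC.[Na+] | intermediate (not isolated)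
10 | methyl (2E,6E,10E)-12-(2,5-dimethoxy-3-methylphenyl)-2-{[(4-methoxybenzyl)oxy]methyl}-6,10-dimethyldodeca-2,6,10-trienoate | COc1cc(C)c(OC)c(C/C=C(C)/CC/C=C(C)/CC/C=C(/C(=O)OC)COCc2ccc(OC)cc2)c1 | intermediate
11 | (2Z,6E,10E)-12-(2,5-dimethoxy-3-methylphenyl)-2-{[(4-methoxybenzyl)oxy]methyl}-6,10-dimethyldodeca-2,6,10-trien-1-ol | COc1cc(C)c(OC)c(C/C=C(C)/CC/C=C(C)/CC/C=C(/CO)COCc2ccc(OC)cc2)c1 | intermediate
12 | (2E,6E,10E)-12-(2,5-dimethoxy-3-methylphenyl)-2-{[(4-methoxybenzyl)oxy]methyl}-6,10-dimethyldodeca-2,6,10-trienal | COc1cc(C)c(OC)c(C/C=C(C)/CC/C=C(C)/CC/C=C(/C=O)COCc2ccc(OC)cc2)c1 | intermediate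
13 | 3-methylbut-2-en-1-ol (prenol) | CC(C)=CCO | starting material
14 | methyl 3-methylbut-2-en-1-yl carbonate | CC(C)=CCOC(=O)OC | intermediate
15 | 4,4,5,5-tetramethyl-2-(2-methylbut-3-en-2-yl)-1,3,2-dioxaborolane | C=CC(C)(C)B1OC(C)(C)C(C)(C)O1 | intermediate
16 | 2-{[(5R,6E,10E,14E)-16-(2,5-dimethoxy-3-methylphenyl)-6-{[(4-methoxybenzyl)oxy]methyl}-2,10,14-trimethylhexadeca-2,6,10,14-tetraen-5-yl]oxy}-4,4,5,5-tetramethyl-1,3,2-dioxaborolane | CC(C)=CC[C@@H](OB1OC(C)(C)C(C)(C)O1)/C(=C/CC/C(C)=C/CC/C(C)=C/Cc2cc(OC)cc(C)c2OC)COCc3ccc(OC)cc3 | intermediate (not isolated)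
17 | (5R,6E,10E,14E)-16-(2,5-dimethoxy-3-methylphenyl)-6-{[(4-methoxybenzyl)oxy]methyl}-2,10,14-trimethylhexadeca-2,6,10,14-tetraen-5-ol | CC(C)=CC[C@@H](O)/C(=C/CC/C(C)=C/CC/C(C)=C/Cc1cc(OC)cc(C)c1OC)COCc2ccc(OC)cc2 | intermediate
18 | 2-[(2E,6E,10E,12R)-12-hydroxy-11-{[(4-methoxybenzyl)oxy]methyl}-3,7,15-trimethylhexadeca-2,6,10,14-tetraen-1-yl]-6-methylcyclohexa-2,5-diene-1,4-dione | CC(C)=CC[C@@H](O)/C(=C/CC/C(C)=C/CC/C(C)=C/CC1=CC(=O)C=C(C)C1=O)COCc2ccc(OC)cc2 | intermediate (not isolated)
19 | 2-[(2E,6E,10E,12R)-12-hydroxy-11-(hydroxymethyl)-3,7,15-trimethylhexadeca-2,6,10,14-tetraen-1-yl]-6-methylcyclohexa-2,5-diene-1,4-dione | CC(C)=CC[C@@H](O)/C(=C/CC/C(C)=C/CC/C(C)=C/CC1=CC(=O)C=C(C)C1=O)CO | target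

**Step count and risks**
Total steps: 10 (eight in the main line plus two for boronate 15). Longest linear sequence: 8 (steps 1–6, 9, 10).

The three steps most likely to fail:

Step 9, the new step. The tertiary boronate may react slowly with the α-branched enal, or the enantioselectivity may be lower than for unbranched aldehydes. The fallback uses known chemistry and sets out from 12. (R)-TRIP-catalysed allylboration with commercial allyl-Bpin, which is established for α,β-unsaturated aldehydes, gives the borate ester F1, hydrolysed on work-up to the allyl carbinol F2. Cross-metathesis of F2 with 2-methyl-2-butene as co-solvent, using the second-generation Grubbs catalyst RuCl2(=CHPh)(PCy3)(H2IMes) in CH2Cl2 at 40 °C, turns the terminal vinyl group into the prenyl terminus. The route is rejoined at 17.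

Step 10. The double duty of the cerium oxidant could over-oxidise the polyene or fragment the homoallylic alcohol during the slower PMB cleavage. The fallback sets out from 17 and separates the two events. DDQ in CH2Cl2/pH 7 buffer at 0 °C removes the PMB group first and gives the dimethoxyarene diol F3. A brief treatment with (NH4)2Ce(NO3)6 (2.2 equiv, MeCN/H2O, 0 °C, 10 min) then oxidises only the arene. The route is rejoined at 19.

Step 4. Retro-Michael loss of the alkoxide, transesterification or a poor E/Z ratio could erode the yield of 10. The fallback sets out from 7 and replaces the olefination by aldol/dehydration. The lithium enolate of methyl 3-[(4-methoxybenzyl)oxy]propanoate (LiN(i-Pr)2, THF, −78 °C) adds to 7 to give the β-hydroxy ester F4 as a diastereomer mixture. MsCl/Et3N converts it to the mesylate F5, and DBU in CH2Cl2 eliminates methanesulfonate to the E-enoate. The route is rejoined at 10.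

**Further compounds**
F1 | step 9 | 2-{[(4R,5E,9E,13E)-15-(2,5-dimethoxy-3-methylphenyl)-5-{[(4-methoxybenzyl)oxy]methyl}-9,13-dimethylpentadeca-1,5,9,13-tetraen-4-yl]oxy}-4,4,5,5-tetramethyl-1,3,2-dioxaborolane | C=CC[C@@H](OB1OC(C)(C)C(C)(C)O1)/C(=C/CC/C(C)=C/CC/C(C)=C/Cc2cc(OC)cc(C)c2OC)COCc3ccc(OC)cc3
F2 | step 9 | (4R,5E,9E,13E)-15-(2,5-dimethoxy-3-methylphenyl)-5-{[(4-methoxybenzyl)oxy]methyl}-9,13-dimethylpentadeca-1,5,9,13-tetraen-4-ol | C=CC[C@@H](O)/C(=C/CC/C(C)=C/CC/C(C)=C/Cc1cc(OC)cc(C)c1OC)COCc2ccc(OC)cc2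
F3 | step 10 | (5R,6E,10E,14E)-16-(2,5-dimethoxy-3-methylphenyl)-6-(hydroxymethyl)-2,10,14-trimethylhexadeca-2,6,10,14-tetraen-5-ol | CC(C)=CC[C@@H](O)/C(=C/CC/C(C)=C/CC/C(C)=C/Cc1cc(OC)cc(C)c1OC)CO
F4 | step 4 | methyl (6E,10E)-12-(2,5-dimethoxy-3-methylphenyl)-3-hydroxy-2-{[(4-methoxybenzyl)oxy]methyl}-6,10-dimethyldodeca-6,10-dienoate (diastereomer mixture) | COc1cc(C)c(OC)c(C/C=C(C)/CC/C=C(C)/CCC(O)C(COCc2ccc(OC)cc2)C(=O)OC)c1
F5 | step 4 | methyl (6E,10E)-12-(2,5-dimethoxy-3-methylphenyl)-2-{[(4-methoxybenzyl)oxy]methyl}-6,10-dimethyl-3-(methylsulfonyloxy)dodeca-6,10-dienoate (diastereomer mixture) | COc1cc(C)c(OC)c(C/C=C(C)/CC/C=C(C)/CCC(OS(C)(=O)=O)C(COCc2ccc(OC)cc2)C(=O)OC)c1
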